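(The constants used here belong to no real substance, and the outcome is calculated.)

The constants were what I went to first when you asked for a quick number.

    first end groups + second end groups → links (k1 = 0.0223 /M/s)
    first end groups + second end groups → rings, rate k2*[first end groups] as long as [second end groups] is above zero (k2 = 1.08 × 10⁻⁴ /s)
    second end groups ⇌ dormant form (K3 = 0.42, k3 = 0.00792 /s)
    second end groups → decomposed reagent (k4 = 9.55 × 10⁻⁴ /s)
    first end groups + links → side product (k5 = 0.0171 /M/s)

| flask | first end groups | second end groups | time | remark |
|---|---|---|---|---|
| north | 48 mM (fed, over 30 min) | 1.02 equiv | 80 min | all else is in the flask from the start; the feed brings no volume worth counting |
| north-west | 48 mM | 1.02 equiv | 80 min | everything together at the start |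
| east | 48 mM (in portions, 2, over 30 min) | 1.02 equiv | 80 min | first portion at the start, last at 30 min |
| south | 48 mM | 1.02 equiv (fed, over 30 min) | 80 min | all else is in the flask from the start; the feed brings no volume worth counting |

- in percentages every species weighs as the first end groups in it: one side product counts as two
- run time (north): 80 min

* which flask leads in amount of side product, in percent of the first end groups charged ("all alike" within 1.5 percentage points) (north / north-west / east / south / all alike)
* how much side product is there at the end, in percent of the first end groups charged: north
* how much side product is there at the end, in percent of the first end groups charged: north-west
* how much side product is there at the end, in percent of the first end groups charged: east
* how much side product is there at the end, in percent of the first end groups charged: south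

Leaving the rings and the dormant form aside, I gave second end groups two pseudo-first-order exits: coupling, at the link constant times [first end groups], and decomposition. With the full charge of first end groups present, coupling took 52.8% of the sum, and this fraction is the coupling share. My zero of the scale was the even split, and north-west sat at about half.

The charge times the share gave me a rough figure for links. One side product counts two, and I guessed that half of those links would be turned, so two and a half cancelled: side product in percent of charge was about the equivalents times the share. For north-west that made 53.9%.

For north and east I took [first end groups] at half the charge while the reagent lived, so the share fell to 35.9%. That gave 36.6% for north and 36.6% for east.

For south I needed a steady level of [second end groups]. Feed less the ring rate, over coupling and decomposition, put it near 10.9 mM, and the link constant times that level times the feed time, with the same guess as before, gave 43.6%. My leader was north-west.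

Your forecast also named north-west, with 35% for north, 51% for north-west, 38% for east and 40% for south, on the ground that “Putting everything in at the start builds the most links soonest”. Its south stood lower than mine.

The flasks gave north-west in the lead: 34.1% for north, 51.4% for north-west, 38.1% for east and 40.0% for south. The forecast was right, and my reckoning named the same leader. North-west still held 21.1% of its first end groups at 80.0 min. My lowered share over the coupling share put north at 68.0% of north-west, and the flasks stood at 66.3%.

For the neighbour of north-west charged with 29 mM, the share came to 40.4%, which gave an estimate of 41.2% side product. The computed result was 34.5%.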